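**Plan**
- Cuts: the O7 and O3' allyl ethers are removed last. Ring D is cut at C5'–C4'' and O4'–C2'' to give a 4'-hydroxyflavan and (S)-3,3-dimethyloxirane-2-carbaldehyde. Ring C is cut at O1–C2, the chain at C3–C4, and the prenyl group at its bond to C2'.
- Forward order: ring B is prenylated first (propargyl ether, semihydrogenation, Claisen rearrangement). The chain is then joined to the ring A salicylaldehyde by Claisen–Schmidt condensation, ring C is closed by a Mitsunobu reaction, and ring D is annulated last in one operation.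
- Enabling feature: ring D is O4'–C2''Me2–C3''H(OH)–C4''H(OH)–C5'. Its three carbons and both hydroxyl oxygens are those of 2,3-epoxy-3-methylbutanal, and C5' is the only free carbon ortho to the phenol oxygen O4'.
- Stereochemistry: C2 (S) comes from Ru/(R,R)-TsDPEN transfer hydrogenation followed by invertive Mitsunobu closure. C3'' (R) comes from Sharpless epoxidation of prenol with D-(−)-diisopropyl tartrate. C4'' (R) comes from Felkin–Anh addition to the epoxy aldehyde in the key step.

Key step: step 13

Remark: locants follow flavan numbering (rings A and C unprimed, ring B primed); ring D is O4'–C2''(Me)2–C3''–C4''–C5'; allyl means prop-2-en-1-yl and prenyl means 3-methylbut-2-en-1-yl.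

**Route**

Step 1
Reactants: 1 3,4-dihydroxyacetophenone
Product: 2 1-[3-hydroxy-4-(methoxymethoxy)phenyl]ethan-1-one
Conditions: MOMCl (1.05 equiv), K2CO3 (1.1 equiv), acetone, 0 → 23 °C
Reagents that add atoms: chloromethyl methyl ether, COCCl
Why: Williamson-type O-alkylation in which one equivalent of carbonate deprotonates only the more acidic 4-OH (para to the acetyl group), so the MOM ether should form there and leave the 3-OH free.

Step 2
Reactants: 2 1-[3-hydroxy-4-(methoxymethoxy)phenyl]ethan-1-one
Product: 3 1-[4-(methoxymethoxy)-3-(2-methylbut-3-yn-2-yloxy)phenyl]ethan-1-one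
Conditions: 3-chloro-3-methylbut-1-yne (2 equiv), K2CO3, KI, CuI (5 mol%), acetone, 56 °C
Reagents that add atoms: 3-chloro-3-methylbut-1-yne, CC(C)(Cl)C#C
Why: Copper-catalysed O-propargylation of a phenol with a tertiary propargylic chloride is the standard entry to aryl 1,1-dimethylpropargyl ethers and tolerates the ketone and the MOM ether.

Step 3
Reactants: 3 1-[4-(methoxymethoxy)-3-(2-methylbut-3-yn-2-yloxy)phenyl]ethan-1-one
Product: 4 1-[4-(methoxymethoxy)-3-(2-methylbut-3-en-2-yloxy)phenyl]ethan-1-one
Conditions: H2 (1 atm), lead-poisoned Pd/CaCO3 (Pb(OAc)2), quinoline, EtOAc, 23 °C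
Reagents that add atoms: none
Why: Lindlar semihydrogenation should stop at the terminal alkene because the poisoned catalyst binds the alkyne far more strongly than the alkene, and the aryl ketone is inert.

Step 4
Reactants: 4 1-[4-(methoxymethoxy)-3-(2-methylbut-3-en-2-yloxy)phenyl]ethan-1-one
Product: 6 1-[3-hydroxy-4-(methoxymethoxy)-2-(3-methylbut-2-en-1-yl)phenyl]ethan-1-one, via ortho-dienone 5 (not isolated)
Conditions: N,N-diethylaniline, 140 °C
Reagents that add atoms: none
Why: Aromatic Claisen rearrangement of the 1,1-dimethylallyl ether delivers the allyl terminus to C2, the only unsubstituted ortho carbon (C4 carries the MOM ether), and tautomerisation of the dienone gives the 2-prenylphenol.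

Step 5
Reactants: 6 1-[3-hydroxy-4-(methoxymethoxy)-2-(3-methylbut-2-en-1-yl)phenyl]ethan-1-one
Product: 7 1-[3-(allyloxy)-4-(methoxymethoxy)-2-(3-methylbut-2-en-1-yl)phenyl]ethan-1-one
Conditions: allyl bromide (1.5 equiv), K2CO3, DMF, 23 °C
Reagents that add atoms: allyl bromide, C=CCBr
Why: Williamson ether synthesis with the reactive allyl bromide caps the flanked 3-OH with a non-migrating group, so that no free phenol sits next to the prenyl group in the later Mitsunobu and acid steps.

Step 6
Reactants: 8 2,4-dihydroxybenzaldehyde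
Product: 9 4-(allyloxy)-2-hydroxybenzaldehyde
Conditions: allyl bromide (1.05 equiv), NaHCO3 (1.2 equiv), KI (10 mol%), MeCN, 80 °C
Reagents that add atoms: allyl bromide, C=CCBr
Why: Regioselective Williamson O-allylation, since the 2-OH is held in a hydrogen bond to the formyl group and the weak base should alkylate only the 4-OH.

Step 7
Reactants: 7 1-[3-(allyloxy)-4-(methoxymethoxy)-2-(3-methylbut-2-en-1-yl)phenyl]ethan-1-one; 9 4-(allyloxy)-2-hydroxybenzaldehyde
Product: 10 (E)-3-[4-(allyloxy)-2-hydroxyphenyl]-1-[3-(allyloxy)-4-(methoxymethoxy)-2-(3-methylbut-2-en-1-yl)phenyl]prop-2-en-1-one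
Conditions: KOH (50% aq., excess), EtOH, 0 → 23 °C
Reagents that add atoms: none
Why: Claisen–Schmidt condensation in which the methyl ketone enolate adds to the non-enolisable aldehyde (present as its phenoxide, hence the excess base) and E1cB dehydration gives the conjugated E-enone, all ether groups being stable to hydroxide.

Step 8
Reactants: 10 (E)-3-[4-(allyloxy)-2-hydroxyphenyl]-1-[3-(allyloxy)-4-(methoxymethoxy)-2-(3-methylbut-2-en-1-yl)phenyl]prop-2-en-1-one
Product: 12 (1R)-1-[3-(allyloxy)-4-(methoxymethoxy)-2-(3-methylbut-2-en-1-yl)phenyl]-3-[4-(allyloxy)-2-hydroxyphenyl]propan-1-ol, via saturated ketone 11 (not isolated)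
Conditions: RuCl[(R,R)-TsDPEN](p-cymene) (5 mol%), HCO2H/Et3N (5:2), EtOAc, 40 °C
Reagents that add atoms: none
Why: Noyori–Ikariya asymmetric transfer hydrogenation in which the ruthenium hydride first reduces the enone C=C in a 1,4-sense and then the aryl ketone through the six-membered outer-sphere transition state, the (R,R)-ligand placing the aryl group against p-cymene so that the carbinol should be R, while the isolated allyl and prenyl alkenes are not touched.

Step 9
Reactants: 12 (1R)-1-[3-(allyloxy)-4-(methoxymethoxy)-2-(3-methylbut-2-en-1-yl)phenyl]-3-[4-(allyloxy)-2-hydroxyphenyl]propan-1-ol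
Product: 13 (2S)-7-(allyloxy)-2-[3-(allyloxy)-4-(methoxymethoxy)-2-(3-methylbut-2-en-1-yl)phenyl]chromane
Conditions: PPh3, DIAD, THF, 0 °C
Reagents that add atoms: none
Why: Intramolecular Mitsunobu etherification in which the ring A phenol displaces the activated benzylic alcohol in an SN2 6-exo-tet closure of ring C with inversion, turning the (R)-carbinol into the (2S)-flavan.

Step 10
Reactants: 13 (2S)-7-(allyloxy)-2-[3-(allyloxy)-4-(methoxymethoxy)-2-(3-methylbut-2-en-1-yl)phenyl]chromane
Product: 14 2-(allyloxy)-4-[(2S)-7-(allyloxy)chroman-2-yl]-3-(3-methylbut-2-en-1-yl)phenol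
Conditions: HCl (1 M in MeOH), 23 °C
Reagents that add atoms: none
Why: Acid-catalysed acetal cleavage (transacetalisation to methanol) frees O4' alone, since aryl allyl ethers are stable to dilute acid and, with O3' capped, no phenol can add to the prenyl alkene.

Step 11
Reactants: 15 3-methylbut-2-en-1-ol
Product: 16 [(2R)-3,3-dimethyloxiran-2-yl]methanol
Conditions: Ti(OiPr)4 (10 mol%), D-(−)-diisopropyl tartrate (12 mol%), t-BuOOH (anhydrous, 2 equiv), 4 Å MS, CH2Cl2, −20 °C; non-aqueous work-up, distillation
Reagents that add atoms: tert-butyl hydroperoxide, CC(C)(C)OO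
Why: Sharpless asymmetric epoxidation in which the titanium tartrate binds both the allylic alcohol and the hydroperoxide, the D-(−)-tartrate directing oxygen to the face that should give the (2R)-epoxy alcohol.

Step 12
Reactants: 16 [(2R)-3,3-dimethyloxiran-2-yl]methanol
Product: 17 (2S)-3,3-dimethyloxirane-2-carbaldehyde
Conditions: TEMPO (10 mol%), PhI(OAc)2 (1.1 equiv), CH2Cl2, 23 °C; used as a dried solution after short-path distillation
Reagents that add atoms: none
Why: TEMPO (oxoammonium) oxidation of the primary alcohol stops at the aldehyde under nearly neutral conditions that leave the acid-sensitive oxirane and its stereocentre intact, the descriptor changing from R to S only because CHO outranks CMe2.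

Step 13
Reactants: 14 2-(allyloxy)-4-[(2S)-7-(allyloxy)chroman-2-yl]-3-(3-methylbut-2-en-1-yl)phenol; 17 (2S)-3,3-dimethyloxirane-2-carbaldehyde
Product: 20 (3R,4R)-8-(allyloxy)-6-[(2S)-7-(allyloxy)chroman-2-yl]-2,2-dimethyl-7-(3-methylbut-2-en-1-yl)chromane-3,4-diol (the 7,3'-di-O-allyl ether of the target), via titanium phenolate 18 (not isolated), via epoxy alcohol 19 (not isolated)
Conditions: Ti(OiPr)4 (1.1 equiv), toluene, 23 °C, then iPrOH removed in vacuo; CH2Cl2, 17 (1.5 equiv), −20 → 0 °C; then 23 °C; aq. potassium sodium tartrate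
Reagents that add atoms: none
Why: Proposed new method: ligand exchange converts 14 into the aryloxytitanium triisopropoxide 18, whose tetravalent titanium binds the formyl oxygen of 17 and delivers the carbonyl carbon through a six-membered cyclic transition state to C5' (bond C5'–C4''), after which the titanium alkoxide–aryloxide chelate of 19 serves as the Lewis acid under which O4' opens the oxirane at C2'' (bond O4'–C2''). The closest known reaction types are the ortho-specific hydroxyalkylation of magnesium or titanium phenolates by chiral alpha-oxygenated aldehydes and the acid- or titanium-promoted distal opening of 2,3-epoxy alcohols, as in the cyclisation of ortho-(2,3-epoxy-3-methylbutyl)phenols to 2,2-dimethylchroman-3-ols. Ring D closes in a 6-endo-tet mode with inversion at C2'', which is not stereogenic. C4'' is set in the C–C bond formation by Felkin–Anh control, because the crowded, weakly Lewis acidic triisopropoxytitanium centre should not chelate the oxirane oxygen, so the arene attacks anti to the C3''–O bond of the (S)-aldehyde and past its small hydrogen to give the anti epoxy alcohol (4''R) and hence the cis-diol, while C3'' keeps the spatial arrangement of 17 since its C–O bond is never broken (it reads R in 19 and 20 only through the changed substituent ranking). The step needs ortho regioselectivity, secured because C5' is the only unsubstituted carbon ortho to the titanium-bearing O4' (C3' carries the allyl ether and the ring A oxygen is capped), and it needs 6-endo over 5-exo opening, secured by the tertiary, cation-stabilising C2'' terminus and by titanium coordination of the oxirane oxygen. Both diol oxygens arrive with 17, so no alkene is oxidised and the prenyl and allyl groups stay untouched.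

Step 14
Reactants: 20 (3R,4R)-8-(allyloxy)-6-[(2S)-7-(allyloxy)chroman-2-yl]-2,2-dimethyl-7-(3-methylbut-2-en-1-yl)chromane-3,4-diol
Product: 21 (3R,4R)-6-[(2S)-7-hydroxychroman-2-yl]-2,2-dimethyl-7-(3-methylbut-2-en-1-yl)chromane-3,4,8-triol (CNP0228510.2)
Conditions: Pd(PPh3)4 (5 mol%), morpholine (6 equiv), THF, 23 °C
Reagents that add atoms: none
Why: Tsuji–Trost deallylation in which zerovalent palladium ionises both aryl allyl ethers to π-allyl complexes that morpholine traps, freeing the 7- and 3'-phenols under neutral conditions that should spare the prenyl alkene, the benzylic cis-diol and C2.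

**Compound list**
1 | 3,4-dihydroxyacetophenone | CC(=O)c1ccc(O)c(O)c1 | starting material
2 | 1-[3-hydroxy-4-(methoxymethoxy)phenyl]ethan-1-one | CC(=O)c1ccc(OCOC)c(O)c1 | intermediate
3 | 1-[4-(methoxymethoxy)-3-(2-methylbut-3-yn-2-yloxy)phenyl]ethan-1-one | CC(=O)c1ccc(OCOC)c(OC(C)(C)C#C)c1 | intermediate
4 | 1-[4-(methoxymethoxy)-3-(2-methylbut-3-en-2-yloxy)phenyl]ethan-1-one | CC(=O)c1ccc(OCOC)c(OC(C)(C)C=C)c1 | intermediate
5 | 5-acetyl-2-(methoxymethoxy)-6-(3-methylbut-2-en-1-yl)cyclohexa-2,4-dien-1-one (ortho-dienone, not isolated) | CC(=O)C1=CC=C(OCOC)C(=O)C1CC=C(C)C | intermediate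
6 | 1-[3-hydroxy-4-(methoxymethoxy)-2-(3-methylbut-2-en-1-yl)phenyl]ethan-1-one | CC(=O)c1ccc(OCOC)c(O)c1CC=C(C)C | intermediate
7 | 1-[3-(allyloxy)-4-(methoxymethoxy)-2-(3-methylbut-2-en-1-yl)phenyl]ethan-1-one | CC(=O)c1ccc(OCOC)c(OCC=C)c1CC=C(C)C | intermediate
8 | 2,4-dihydroxybenzaldehyde | O=Cc1ccc(O)cc1O | starting material
9 | 4-(allyloxy)-2-hydroxybenzaldehyde | O=Cc1ccc(OCC=C)cc1O | intermediate
10 | (E)-3-[4-(allyloxy)-2-hydroxyphenyl]-1-[3-(allyloxy)-4-(methoxymethoxy)-2-(3-methylbut-2-en-1-yl)phenyl]prop-2-en-1-one | O=C(/C=C/c1ccc(OCC=C)cc1O)c1ccc(OCOC)c(OCC=C)c1CC=C(C)C | intermediate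
11 | 3-[4-(allyloxy)-2-hydroxyphenyl]-1-[3-(allyloxy)-4-(methoxymethoxy)-2-(3-methylbut-2-en-1-yl)phenyl]propan-1-one (not isolated) | O=C(CCc1ccc(OCC=C)cc1O)c1ccc(OCOC)c(OCC=C)c1CC=C(C)C | intermediate
12 | (1R)-1-[3-(allyloxy)-4-(methoxymethoxy)-2-(3-methylbut-2-en-1-yl)phenyl]-3-[4-(allyloxy)-2-hydroxyphenyl]propan-1-ol | O[C@H](CCc1ccc(OCC=C)cc1O)c1ccc(OCOC)c(OCC=C)c1CC=C(C)C | intermediate
13 | (2S)-7-(allyloxy)-2-[3-(allyloxy)-4-(methoxymethoxy)-2-(3-methylbut-2-en-1-yl)phenyl]chromane | CC(C)=CCc1c([C@@H]2CCc3ccc(OCC=C)cc3O2)ccc(OCOC)c1OCC=C | intermediate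
14 | 2-(allyloxy)-4-[(2S)-7-(allyloxy)chroman-2-yl]-3-(3-methylbut-2-en-1-yl)phenol | CC(C)=CCc1c([C@@H]2CCc3ccc(OCC=C)cc3O2)ccc(O)c1OCC=C | intermediate
15 | 3-methylbut-2-en-1-ol | CC(C)=CCO | starting material
16 | [(2R)-3,3-dimethyloxiran-2-yl]methanol | CC1(C)O[C@@H]1CO | intermediate
17 | (2S)-3,3-dimethyloxirane-2-carbaldehyde | CC1(C)O[C@@H]1C=O | intermediate
18 | triisopropoxytitanium phenolate of 14, titanium on O4' (not isolated) | CC(C)=CCc1c([C@@H]2CCc3ccc(OCC=C)cc3O2)ccc(O[Ti](OC(C)C)(OC(C)C)OC(C)C)c1OCC=C | intermediate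
19 | (R)-{3-(allyloxy)-5-[(2S)-7-(allyloxy)chroman-2-yl]-2-hydroxy-4-(3-methylbut-2-en-1-yl)phenyl}[(2R)-3,3-dimethyloxiran-2-yl]methanol, the anti epoxy alcohol, present as its titanium chelate (metal-free form drawn, not isolated) | CC(C)=CCc1c([C@@H]2CCc3ccc(OCC=C)cc3O2)cc([C@@H](O)[C@H]4OC4(C)C)c(O)c1OCC=C | intermediate
20 | (3R,4R)-8-(allyloxy)-6-[(2S)-7-(allyloxy)chroman-2-yl]-2,2-dimethyl-7-(3-methylbut-2-en-1-yl)chromane-3,4-diol | CC(C)=CCc1c([C@@H]2CCc3ccc(OCC=C)cc3O2)cc2c(c1OCC=C)OC(C)(C)[C@H](O)[C@@H]2O | intermediate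
21 | (3R,4R)-6-[(2S)-7-hydroxychroman-2-yl]-2,2-dimethyl-7-(3-methylbut-2-en-1-yl)chromane-3,4,8-triol | CC(C)=CCc1c([C@@H]2CCc3ccc(O)cc3O2)cc2c(c1O)OC(C)(C)[C@H](O)[C@@H]2O | target

**Step count and risks**
Total step count: 14. Longest linear sequence: 11 steps (steps 1–5, 7–10, 13, 14).

Most likely to fail, in order:

1. Step 13 (key step). The addition could run under chelation control and give the syn adduct, which leads to the trans-diol series. The ortho-oxybenzylic titanium alkoxide could also ionise to a quinone methide, or the tertiary oxirane could rearrange under the Lewis acid before O4' attacks. The fallback builds ring D from an alkene and sets out from 14. Ortho-specific chromenylation with 3-methylbut-2-enal (PhB(OH)2, AcOH, toluene, reflux; benzodioxaborin, quinone methide, oxa-6π electrocyclisation) would give the 2H-chromene F1. Jacobsen–Katsuki epoxidation ((R,R)-N,N'-bis(3,5-di-tert-butylsalicylidene)-1,2-cyclohexanediaminomanganese chloride, NaOCl, 4-phenylpyridine N-oxide, CH2Cl2, 0 °C) prefers the conjugated cis-alkene over the isolated prenyl and allyl alkenes and is expected to give the (3''R,4''R)-epoxide F2. Halide-catalysed CO2 insertion (CO2, Bu4NBr, 60 °C) proceeds by double inversion at C4'', hence net retention, and would give the cis-fused cyclic carbonate F3. Methanolysis (K2CO3, MeOH) would then release the cis-diol, and the route is rejoined at 20.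

2. Step 9. The activated carbinol (para-alkoxy, ortho-prenyl aryl) could ionise to a benzylic cation, which would erode the enantiomeric purity at C2, or it could eliminate to the styrene. The fallback closes ring C through the aryl–oxygen bond O1–C8a, so the carbinol C–O bond is never broken; it sets out from 7. Condensation (KOH, EtOH) with 4-(allyloxy)-2-bromobenzaldehyde F4 (from commercial 2-bromo-4-hydroxybenzaldehyde, allyl bromide and K2CO3) would give the bromo enone F5. Transfer hydrogenation with the enantiomeric catalyst RuCl[(S,S)-TsDPEN](p-cymene) would pass through the saturated bromo ketone F6 to the (1S)-bromo alcohol F7. Intramolecular Ullmann etherification (CuI, 1,10-phenanthroline, Cs2CO3, toluene, 110 °C) retains the carbinol configuration and would return the route to 13.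

3. Step 8. The tandem reduction could stall after the 1,4-reduction or divert to 1,2-reduction, and facial discrimination could drop because the ortho-prenyl group twists the aryl ketone. The fallback separates the two reductions and changes the reductant class; it sets out from 10. Conjugate reduction with [(Ph3P)CuH]6 (toluene, 23 °C) would give ketone 11, now isolated. Corey–Bakshi–Shibata reduction ((S)-Me-CBS oxazaborolidine, catecholborane, toluene, −78 °C) would then return the route to 12; no new compound arises.

**Further compounds**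
F1 | step 13 | 8-(allyloxy)-6-[(2S)-7-(allyloxy)chroman-2-yl]-2,2-dimethyl-7-(3-methylbut-2-en-1-yl)-2H-chromene | CC(C)=CCc1c([C@@H]2CCc3ccc(OCC=C)cc3O2)cc2c(c1OCC=C)OC(C)(C)C=C2
F2 | step 13 | (3R,4R)-3,4-epoxy-3,4-dihydro derivative of F1 (chromene oxide) | CC(C)=CCc1c([C@@H]2CCc3ccc(OCC=C)cc3O2)cc2c(c1OCC=C)OC(C)(C)[C@@H]3O[C@H]23
F3 | step 13 | cis-fused cyclic carbonate of the (3R,4R)-diol 20 | CC(C)=CCc1c([C@@H]2CCc3ccc(OCC=C)cc3O2)cc2c(c1OCC=C)OC(C)(C)[C@@H]3OC(=O)O[C@H]23
F4 | step 9 | 4-(allyloxy)-2-bromobenzaldehyde | O=Cc1ccc(OCC=C)cc1Br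
F5 | step 9 | (E)-3-[4-(allyloxy)-2-bromophenyl]-1-[3-(allyloxy)-4-(methoxymethoxy)-2-(3-methylbut-2-en-1-yl)phenyl]prop-2-en-1-one | O=C(/C=C/c1ccc(OCC=C)cc1Br)c1ccc(OCOC)c(OCC=C)c1CC=C(C)C
F6 | step 9 | 3-[4-(allyloxy)-2-bromophenyl]-1-[3-(allyloxy)-4-(methoxymethoxy)-2-(3-methylbut-2-en-1-yl)phenyl]propan-1-one | O=C(CCc1ccc(OCC=C)cc1Br)c1ccc(OCOC)c(OCC=C)c1CC=C(C)C
F7 | step 9 | (1S)-1-[3-(allyloxy)-4-(methoxymethoxy)-2-(3-methylbut-2-en-1-yl)phenyl]-3-[4-(allyloxy)-2-bromophenyl]propan-1-ol | O[C@@H](CCc1ccc(OCC=C)cc1Br)c1ccc(OCOC)c(OCC=C)c1CC=C(C)C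
F0 | step 8 | none | none
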